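**Retrosynthetic overview**

- The last skeletal bond is C3''–C4'' (side chain numbered C1''–C17'' outward from ring carbon C3). It is made by acyl Sonogashira coupling of acid chloride 17 with terminal diyne 10, followed by removal of one O-silyl group.
- The strategy rests on the (S)-carbinol C8'' being bonded directly to the Z alkene C9''=C10''. Cutting C8''–C9'' gives (Z)-1-iodonon-1-ene 3 and silyl diynal 6, and an asymmetric Nozaki–Hiyama–Kishi alkenylation sets alkene geometry and carbinol configuration together.
- The quaternary (S)-C3 is set by enantioselective Michael addition of ferulenol 14 (from 4-hydroxycoumarin and farnesyl methyl carbonate) to acrolein. The aldehyde is then oxidised and converted to the acid chloride.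
- Rings: the benzene ring (ring A) and the pyran-2,4-dione ring (ring B) come intact from 4-hydroxycoumarin. No ring is formed or opened anywhere in the route.

Key step: step 4

Remark: the absolute sense of induction in the two catalyst-controlled steps (4 and 9) is predicted by analogy only. Each catalyst is available in both enantiomeric or quasi-enantiomeric forms, and the form that gives the (S) centre is the one used.

**Step 1**
Reactants: 1 non-1-yne
Product: 2 1-iodonon-1-yne
Conditions: NIS (1.1 equiv), AgNO3 (10 mol%), acetone, rt, dark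
Reagents that add atoms: N-iodosuccinimide, O=C1CCC(=O)N1I
Why: Silver-catalysed electrophilic iodination of a terminal alkyne (a silver acetylide is iodinated by NIS) is the routine way to prepare 1-iodoalkynes.

**Step 2**
Reactants: 2 1-iodonon-1-yne
Product: 3 (Z)-1-iodonon-1-ene
Conditions: 2-nitrobenzenesulfonohydrazide (2 equiv), Et3N, THF/i-PrOH, rt
Reagents that add atoms: none
Why: Diimide released from the sulfonyl hydrazide transfers two hydrogens to the same face of the iodoalkyne (diimide reduction), so only the Z iodoalkene should form and the C–I bond is left alone.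

**Step 3**
Reactants: 4 1,4-bis(trimethylsilyl)buta-1,3-diyne
Product: 6 5-(trimethylsilyl)penta-2,4-diynal, via lithium 4-(trimethylsilyl)buta-1,3-diyn-1-ide 5 (not isolated)
Conditions: MeLi·LiBr (1.0 equiv), Et2O, 0 °C → rt; DMF, THF, −78 → 0 °C; inverse quench into aq. KH2PO4, 0 °C
Reagents that add atoms: N,N-dimethylformamide, CN(C)C=O
Why: MeLi·LiBr cleaves one C–Si bond selectively (the mono-anion loses the second silyl group far more slowly), and formylation of the lithium acetylide with DMF followed by inverse quench into phosphate buffer releases the ynal without dimethylamine adding to it.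

**Step 4**
Reactants: 3 (Z)-1-iodonon-1-ene; 6 5-(trimethylsilyl)penta-2,4-diynal
Product: 8 (5S,6Z)-1-(trimethylsilyl)tetradec-6-ene-1,3-diyn-5-ol, via (Z)-non-1-enylchromium dichloride 7 (not isolated)
Conditions: CrCl2 (3 equiv), N-{2-[(4S)-4-isopropyl-4,5-dihydro-1,3-oxazol-2-yl]-6-methylphenyl}methanesulfonamide (3.3 equiv), Et3N (3.3 equiv), NiCl2 (5 mol%), THF, rt; 3 in 1.5-fold excess; aq. potassium sodium tartrate work-up
Reagents that add atoms: none
Why: Divalent chromium reduces NiCl2 to zerovalent nickel, which inserts into the C–I bond of 3 with retention of the Z geometry; the alkenyl group is then handed over to trivalent chromium carrying the deprotonated oxazoline–sulfonamide ligand (7), and this alkenylchromium adds 1,2 to the aldehyde of 6 to form C8''–C9'' while more divalent chromium returns nickel to the zerovalent state. The closest known reaction type is the asymmetric Nozaki–Hiyama–Kishi coupling of alkenyl iodides with aldehydes mediated by chiral sulfonamide ligands on chromium; no ring closes. The new C8'' stereocentre is controlled by the chiral ligand, which holds the aldehyde on chromium so that the alkenyl group reaches one enantioface; the ligand enantiomer (from L- or D-valinol) that delivers the (5S) carbinol is used, and Mosher ester analysis of 8 should confirm the configuration. Three selectivities are needed: 1,2- over 1,4-addition, secured by the oxophilic alkenylchromium and the unhindered formyl group; retention of the Z alkene, secured because oxidative addition and nickel-to-chromium transmetalation are stereoretentive for 1,2-disubstituted alkenyl iodides; and enantioface selection, helped by the large shape difference between the rod-like diynyl substituent and the formyl hydrogen. The trimethylsilyl cap removes the acidic alkyne C–H that would protonate the organochromium, and because the reagent does not add to the diyne, the Z alkene never has to be made by partial reduction of a triple bond beside the diyne.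

**Step 5**
Reactants: 8 (5S,6Z)-1-(trimethylsilyl)tetradec-6-ene-1,3-diyn-5-ol
Product: 9 tert-butyl(dimethyl){[(5S,6Z)-1-(trimethylsilyl)tetradec-6-ene-1,3-diyn-5-yl]oxy}silane
Conditions: TBSCl (1.3 equiv), imidazole (2.5 equiv), DMF, 0 °C → rt
Reagents that add atoms: tert-butyldimethylsilyl chloride, CC(C)(C)[Si](C)(C)Cl
Why: Imidazole-promoted O-silylation of a secondary alcohol masks the hydroxyl against acylation in step 12 with a group that survives K2CO3/MeOH; the stereocentre is not touched.

**Step 6**
Reactants: 9 tert-butyl(dimethyl){[(5S,6Z)-1-(trimethylsilyl)tetradec-6-ene-1,3-diyn-5-yl]oxy}silane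
Product: 10 tert-butyl(dimethyl){[(5S,6Z)-tetradec-6-ene-1,3-diyn-5-yl]oxy}silane
Conditions: K2CO3 (0.2 equiv), MeOH/THF, 0 °C; kept cold in solution and used at once in step 12
Reagents that add atoms: none
Why: Methoxide-catalysed protodesilylation cleaves the C(sp)–Si bond much faster than the O–Si bond of the hindered TBS ether, and the sensitive terminal diyne is not stored.

**Step 7**
Reactants: 11 (2E,6E)-farnesol
Product: 12 (2E,6E)-farnesyl methyl carbonate
Conditions: ClCO2Me (1.5 equiv), pyridine, CH2Cl2, 0 °C
Reagents that add atoms: methyl chloroformate, COC(=O)Cl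
Why: Acylation of the primary allylic alcohol with a chloroformate under pyridine is non-ionising, so no allylic transposition occurs and both E alkenes are kept.

**Step 8**
Reactants: 12 (2E,6E)-farnesyl methyl carbonate; 13 4-hydroxycoumarin
Product: 14 ferulenol, 4-hydroxy-3-[(2E,6E)-3,7,11-trimethyldodeca-2,6,10-trien-1-yl]-2H-chromen-2-one
Conditions: 13 (3 equiv), Pd(PPh3)4 (3 mol%), THF, rt → 40 °C
Reagents that add atoms: none
Why: In this Tsuji–Trost allylation zerovalent palladium ionises the carbonate to a π-farnesyl complex, the methoxide released after loss of CO2 deprotonates the acidic coumarin, and the soft C3 nucleophile attacks the unsubstituted allyl terminus to give the linear E product; O-allylation is reversible under the catalysis and excess 13 suppresses double allylation.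

**Step 9**
Reactants: 14 ferulenol
Product: 15 3-{(3S)-2,4-dioxo-3-[(2E,6E)-3,7,11-trimethyldodeca-2,6,10-trien-1-yl]-3,4-dihydro-2H-chromen-3-yl}propanal
Conditions: acrolein (2 equiv), 9-O-(phenanthren-9-yl)cupreidine (10 mol%), CH2Cl2, −25 °C
Reagents that add atoms: acrolein, C=CC=O
Why: Proposed new method: the enolic 3-alkyl-4-hydroxycoumarin (pKa about 5) protonates the quinuclidine nitrogen to give a tight chiral ion pair, the 6'-OH of the catalyst hydrogen-bonds acrolein, and C3 attacks the β-carbon to form the quaternary centre, whose configuration is set by the catalyst distinguishing the two faces of an enolate flanked by the aryl-bound C4–O and the ring-oxygen-bound C2=O (cupreidine catalyst or its cupreine quasi-enantiomer, whichever gives S); the closest known reaction type is the cinchona-alkaloid-catalysed asymmetric Michael addition of α-substituted β-keto esters to acrolein that forms quaternary centres.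

**Step 10**
Reactants: 15 3-{(3S)-2,4-dioxo-3-[(2E,6E)-3,7,11-trimethyldodeca-2,6,10-trien-1-yl]-3,4-dihydro-2H-chromen-3-yl}propanal
Product: 16 3-{(3S)-2,4-dioxo-3-[(2E,6E)-3,7,11-trimethyldodeca-2,6,10-trien-1-yl]-3,4-dihydro-2H-chromen-3-yl}propanoic acid
Conditions: NaClO2, NaH2PO4, 2-methylbut-2-ene (30 equiv), t-BuOH/H2O, 0 °C → rt
Reagents that add atoms: sodium chlorite, [Na+].[O-]Cl=O
Why: Pinnick oxidation converts the aldehyde to the acid at about pH 4, where the base-sensitive aryl lactone is stable, and the large excess of 2-methylbut-2-ene traps HOCl before it reaches the farnesyl alkenes; the quaternary centre cannot epimerise.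

**Step 11**
Reactants: 16 3-{(3S)-2,4-dioxo-3-[(2E,6E)-3,7,11-trimethyldodeca-2,6,10-trien-1-yl]-3,4-dihydro-2H-chromen-3-yl}propanoic acid
Product: 17 3-{(3S)-2,4-dioxo-3-[(2E,6E)-3,7,11-trimethyldodeca-2,6,10-trien-1-yl]-3,4-dihydro-2H-chromen-3-yl}propanoyl chloride
Conditions: 1-chloro-N,N,2-trimethylprop-1-en-1-amine (1.2 equiv), CH2Cl2, 0 °C → rt; used crude
Reagents that add atoms: 1-chloro-N,N,2-trimethylprop-1-en-1-amine (Ghosez's reagent), CC(C)=C(Cl)N(C)C
Why: The α-chloroenamine forms the acid chloride under neutral conditions without free HCl, which spares the acid-sensitive trisubstituted alkenes, and its amide by-product is inert in the next step.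

**Step 12**
Reactants: 10 tert-butyl(dimethyl){[(5S,6Z)-tetradec-6-ene-1,3-diyn-5-yl]oxy}silane; 17 3-{(3S)-2,4-dioxo-3-[(2E,6E)-3,7,11-trimethyldodeca-2,6,10-trien-1-yl]-3,4-dihydro-2H-chromen-3-yl}propanoyl chloride
Product: 18 (3S)-3-[(8S,9Z)-8-{[tert-butyl(dimethyl)silyl]oxy}-3-oxoheptadec-9-ene-4,6-diyn-1-yl]-3-[(2E,6E)-3,7,11-trimethyldodeca-2,6,10-trien-1-yl]-2H-chromene-2,4(3H)-dione
Conditions: PdCl2(PPh3)2 (5 mol%), CuI (10 mol%), Et3N (1.5 equiv), THF, 0 °C → rt, argon
Reagents that add atoms: none
Why: In this acyl Sonogashira coupling the copper acetylide of the terminal diyne transmetalates to the acylpalladium chloride formed from 17 and reductive elimination forms C3''–C4''; forming the bond at the ketone oxidation level avoids a C3'' alkoxide that would translactonise onto the aryl lactone, and Et3N is too weak a nucleophile to open the chromandione.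

**Step 13**
Reactants: 18 (3S)-3-[(8S,9Z)-8-{[tert-butyl(dimethyl)silyl]oxy}-3-oxoheptadec-9-ene-4,6-diyn-1-yl]-3-[(2E,6E)-3,7,11-trimethyldodeca-2,6,10-trien-1-yl]-2H-chromene-2,4(3H)-dione
Product: 19 (3S)-3-[(8S,9Z)-8-hydroxy-3-oxoheptadec-9-ene-4,6-diyn-1-yl]-3-[(2E,6E)-3,7,11-trimethyldodeca-2,6,10-trien-1-yl]-2H-chromene-2,4(3H)-dione (CNP0346147.1)
Conditions: HF·pyridine, pyridine, THF, 0 °C → rt; MeOSiMe3 quench
Reagents that add atoms: none
Why: Buffered, mildly acidic fluoride cleaves the secondary TBS ether while leaving the chromandione, the diynone and the doubly activated carbinol intact, whereas basic fluoride sources could open the lactone or trigger retro-Michael loss of the coumarin.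

**Compound list**

1 | non-1-yne | CCCCCCCC#C | starting material
2 | 1-iodonon-1-yne | CCCCCCCC#CI | intermediate
3 | (Z)-1-iodonon-1-ene | CCCCCCC/C=C\I | intermediate
4 | 1,4-bis(trimethylsilyl)buta-1,3-diyne | C[Si](C)(C)C#CC#C[Si](C)(C)C | starting material
5 | lithium 4-(trimethylsilyl)buta-1,3-diyn-1-ide | C[Si](C)(C)C#CC#C[Li] | intermediate (not isolated)
6 | 5-(trimethylsilyl)penta-2,4-diynal | C[Si](C)(C)C#CC#CC=O | intermediate
7 | (Z)-non-1-enylchromium dichloride (trivalent chromium; sulfonamide ligand and solvent on the metal not drawn) | CCCCCCC/C=C\[Cr](Cl)Cl | intermediate (not isolated)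
8 | (5S,6Z)-1-(trimethylsilyl)tetradec-6-ene-1,3-diyn-5-ol | CCCCCCC/C=C\[C@H](O)C#CC#C[Si](C)(C)C | intermediate
9 | tert-butyl(dimethyl){[(5S,6Z)-1-(trimethylsilyl)tetradec-6-ene-1,3-diyn-5-yl]oxy}silane | CCCCCCC/C=C\[C@H](O[Si](C)(C)C(C)(C)C)C#CC#C[Si](C)(C)C | intermediate
10 | tert-butyl(dimethyl){[(5S,6Z)-tetradec-6-ene-1,3-diyn-5-yl]oxy}silane | CCCCCCC/C=C\[C@H](O[Si](C)(C)C(C)(C)C)C#CC#C | intermediate
11 | (2E,6E)-farnesol | OC/C=C(\C)CC/C=C(\C)CCC=C(C)C | starting material
12 | (2E,6E)-farnesyl methyl carbonate | COC(=O)OC/C=C(\C)CC/C=C(\C)CCC=C(C)C | intermediate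
13 | 4-hydroxycoumarin | OC1=CC(=O)Oc2ccccc12 | starting material
14 | ferulenol, 4-hydroxy-3-[(2E,6E)-3,7,11-trimethyldodeca-2,6,10-trien-1-yl]-2H-chromen-2-one | OC1=C(C/C=C(\C)CC/C=C(\C)CCC=C(C)C)C(=O)Oc2ccccc12 | intermediate
15 | 3-{(3S)-2,4-dioxo-3-[(2E,6E)-3,7,11-trimethyldodeca-2,6,10-trien-1-yl]-3,4-dihydro-2H-chromen-3-yl}propanal | O=CCC[C@@]1(C/C=C(\C)CC/C=C(\C)CCC=C(C)C)C(=O)Oc2ccccc2C1=O | intermediate
16 | 3-{(3S)-2,4-dioxo-3-[(2E,6E)-3,7,11-trimethyldodeca-2,6,10-trien-1-yl]-3,4-dihydro-2H-chromen-3-yl}propanoic acid | OC(=O)CC[C@@]1(C/C=C(\C)CC/C=C(\C)CCC=C(C)C)C(=O)Oc2ccccc2C1=O | intermediate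
17 | 3-{(3S)-2,4-dioxo-3-[(2E,6E)-3,7,11-trimethyldodeca-2,6,10-trien-1-yl]-3,4-dihydro-2H-chromen-3-yl}propanoyl chloride | ClC(=O)CC[C@@]1(C/C=C(\C)CC/C=C(\C)CCC=C(C)C)C(=O)Oc2ccccc2C1=O | intermediate
18 | (3S)-3-[(8S,9Z)-8-{[tert-butyl(dimethyl)silyl]oxy}-3-oxoheptadec-9-ene-4,6-diyn-1-yl]-3-[(2E,6E)-3,7,11-trimethyldodeca-2,6,10-trien-1-yl]-2H-chromene-2,4(3H)-dione | CCCCCCC/C=C\[C@H](O[Si](C)(C)C(C)(C)C)C#CC#CC(=O)CC[C@@]1(C/C=C(\C)CC/C=C(\C)CCC=C(C)C)C(=O)Oc2ccccc2C1=O | intermediate
19 | (3S)-3-[(8S,9Z)-8-hydroxy-3-oxoheptadec-9-ene-4,6-diyn-1-yl]-3-[(2E,6E)-3,7,11-trimethyldodeca-2,6,10-trien-1-yl]-2H-chromene-2,4(3H)-dione | CCCCCCC/C=C\[C@H](O)C#CC#CC(=O)CC[C@@]1(C/C=C(\C)CC/C=C(\C)CCC=C(C)C)C(=O)Oc2ccccc2C1=O | target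

**Step count**

Total: 13 steps. Longest linear sequence: 7 steps (1, 2, 4, 5, 6, 12, 13 from non-1-yne; equally 7, 8, 9, 10, 11, 12, 13 from farnesol).

**Steps most likely to fail**

1. Step 9 (proposed new method). The catalyst may discriminate poorly between the two faces of the coumarin enolate, because C3 is flanked by two carbonyl-type carbons that differ only further out, and an uncatalysed racemic background addition would erode the selectivity further. The fallback sets out from 14 and comes back at 15. Triethylamine-catalysed Michael addition of 14 to acrolein in CH2Cl2 should give the racemic aldehyde, rac-3-[2,4-dioxo-3-farnesyl-3,4-dihydro-2H-chromen-3-yl]propanal F1. Preparative chromatography on a chiral stationary phase (amylose tris(3,5-dimethylphenylcarbamate), CO2/i-PrOH) then separates the (S) antipode, which is 15, from the (R)-aldehyde F2. Both operations are known chemistry.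

2. Step 4 (key step). The small, linear ynal may give insufficient enantioface selection, the sensitive ynal may oligomerise in the amine-containing medium before it is captured, and some Z to E leakage at the nickel stage is possible. The fallback sets out from 3 and 6 and comes back at 8. Ligand-free coupling with CrCl2 and catalytic NiCl2 in DMF should give the racemic carbinol, (6Z)-1-(trimethylsilyl)tetradec-6-ene-1,3-diyn-5-ol F3. MnO2 in CH2Cl2 oxidises this doubly activated alcohol to the ketone, (6Z)-1-(trimethylsilyl)tetradec-6-ene-1,3-diyn-5-one F4. Corey–Bakshi–Shibata reduction ((S)-2-methyl-CBS-oxazaborolidine, catecholborane, toluene, −78 °C), with the Z-alkenyl arm acting as the large group and the rod-like diynyl arm as the small one, then sets C8'' by reagent control and returns 8.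

3. Step 12. Triethylamine may dehydrochlorinate the α-CH2 acid chloride to a ketene or trigger β-elimination of the coumarin, the terminal diyne may dimerise oxidatively or polymerise under copper, and chloride may add to the diynone. The fallback sets out from 10 and 17 and comes back at 18. Diyne 10 is deprotonated with LiN(SiMe3)2 at −78 °C and stannylated with Bu3SnCl to the alkynylstannane, tributyl{(5S,6Z)-5-{[tert-butyl(dimethyl)silyl]oxy}tetradec-6-ene-1,3-diyn-1-yl}stannane F5. Stille acylation with 17 (PdCl2(PPh3)2 cat., 1,2-dichloroethane, rt → 50 °C, no amine and no copper) then forms the same C3''–C4'' bond and gives 18.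

**Further compounds**

F1 | step 9 | rac-3-{2,4-dioxo-3-[(2E,6E)-3,7,11-trimethyldodeca-2,6,10-trien-1-yl]-3,4-dihydro-2H-chromen-3-yl}propanal | O=CCCC1(C/C=C(\C)CC/C=C(\C)CCC=C(C)C)C(=O)Oc2ccccc2C1=O
F2 | step 9 | 3-{(3R)-2,4-dioxo-3-[(2E,6E)-3,7,11-trimethyldodeca-2,6,10-trien-1-yl]-3,4-dihydro-2H-chromen-3-yl}propanal | O=CCC[C@]1(C/C=C(\C)CC/C=C(\C)CCC=C(C)C)C(=O)Oc2ccccc2C1=O
F3 | step 4 | rac-(6Z)-1-(trimethylsilyl)tetradec-6-ene-1,3-diyn-5-ol | CCCCCCC/C=C\C(O)C#CC#C[Si](C)(C)C
F4 | step 4 | (6Z)-1-(trimethylsilyl)tetradec-6-ene-1,3-diyn-5-one | CCCCCCC/C=C\C(=O)C#CC#C[Si](C)(C)C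
F5 | step 12 | tributyl{(5S,6Z)-5-{[tert-butyl(dimethyl)silyl]oxy}tetradec-6-ene-1,3-diyn-1-yl}stannane | CCCCCCC/C=C\[C@H](O[Si](C)(C)C(C)(C)C)C#CC#C[Sn](CCCC)(CCCC)CCCC
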